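In a one-step world, a single balance would tell me what is in the flask, but this flask has more steps and a dormant side pool.

    starting complex + incoming ligand ⇌ leaving ligand + complex with one exchanged (K1 = 1.2, k1 = 0.053 M⁻¹ min⁻¹)
    complex with one exchanged + incoming ligand ⇌ leaving ligand + complex with two exchanged (K2 = 0.089, k2 = 0.022 M⁻¹ min⁻¹)
    complex with two exchanged + incoming ligand ⇌ leaving ligand + complex with three exchanged (K3 = 1.1, k3 = 0.018 M⁻¹ min⁻¹)
    complex with three exchanged + incoming ligand ⇌ leaving ligand + complex with four exchanged (K4 = 2.0, k4 = 0.068 M⁻¹ min⁻¹)
    starting complex ⇌ dormant form (K5 = 1.8, k5 = 0.0093 min⁻¹)

- Thursday's: starting complex 40 mM; incoming ligand 52.0 mM; time 12 h
- Friday's: starting complex 40 mM; incoming ligand 78.0 mM; time 12 h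

* which of these there is most of at the end, counted by the starting complex in it, Thursday's (starting complex / complex with three exchanged / complex with one exchanged / complex with four exchanged / complex with two exchanged)
* which of these there is most of at the end, counted by the starting complex in it, Friday's (starting complex / complex with three exchanged / complex with one exchanged / complex with four exchanged / complex with two exchanged)
* final amount of the leader among these, as a percentage of the starting complex charged, in Thursday's
* final amount of the leader among these, as a percentage of the starting complex charged, in Friday's

I begin with the first exchange and the dormant form. The dormant form balances with the starting complex at a half-life of 0.799 h, short against 12 h, so I count the starting complex as one part in 2.80 of its pool. The first step then behaves as if its constant were 0.429. Each exchange uses one incoming ligand and frees one leaving ligand, so one quadratic gives 17.9 mM exchanged in Thursday's flask.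

What I carry forward is the ligand ratio, [incoming ligand]/[leaving ligand], which is 1.90 for Thursday's flask. With the first two steps balanced, the ratio times 1.2 gives complex with one exchanged per starting complex, and the ratio times 0.089 gives complex with two exchanged per complex with one exchanged. Complex with one exchanged therefore stands above starting complex from a lower crossing of 0.833, and above complex with two exchanged up to an upper crossing of 11.2. The upper crossing compares those two complexes and no others: with the later steps balanced too, complex with four exchanged per complex with one exchanged is 0.089 times 1.1 times 2.0 times the cube of the ratio, and that reaches one at a level point of 1.72.

Now the settings, by hand. More incoming ligand raises the ratio: Friday's flask exchanges 21.3 mM and has a ratio of 2.66, higher than Thursday's. More time lowers it, since each later exchange takes an incoming ligand and frees a leaving one. More starting complex lowers it too. Both flasks lie above the lower crossing and below the upper one, but also above the level point, so balance at these ratios favours complex with four exchanged over complex with one exchanged. I still name complex with one exchanged in both, as a judgement on time. Material reaches the later complexes through complex with two exchanged, which balance puts at 16.9 % of complex with one exchanged in Thursday's flask and 23.7 % in Friday's. The third step's forward half-life at the full charge of incoming ligand is 12.3 h for Thursday's flask and 8.23 h for Friday's, neither of them short against 12 h. Allowing for the second step, I reckon 38.4 % for Thursday's flask and 43.1 % for Friday's.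

The forecast names complex with one exchanged for Thursday's flask and complex with one exchanged for Friday's, at 35 % and 39 %, lower than my figures. Its grounds are that “little material gets past the one-exchanged complex”.

The flask gives complex with one exchanged at 31.3 % on Thursday and complex with one exchanged at 36.8 % on Friday, with the ligand ratio read at 1.87 and 2.16, both between the crossings and above the level point. In Thursday's flask the first step, taken alone, relaxes with a half-life of 3.20 h, short against 12 h and shorter than the 12.2 h of the third step, and complex with four exchanged stands at 0.584 %.

Take a neighbour of Thursday's flask charged with 160 mM of starting complex, where incoming ligand is the limiting reagent. The same reckoning exchanges 32.6 mM, and its ratio of 0.596 lies below the lower crossing, so I expect starting complex to lead. The computed flask ends with starting complex at 28.7 % and complex with one exchanged at 18.5 %, at a ratio of 0.554.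

The numbers are those of an exercise; no experiment stands behind them.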